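In a one-step world substrate would fall at a single first-order constant whatever the charge, and the runs do not allow that.

| flask | substrate | remark | time |
|---|---|---|---|
| east | 0.017 M | run made earlier |  |
| south-west | 0.051 M | run made earlier |  |
| south | 0.16 M | run made earlier |  |
| summer | 0.15 M |  | 5.0 min |
| midnight | 0.015 M |  | 5.0 min |
| dawn | 0.050 M |  | 5.0 min |
| autumn | 0.025 M |  | 5.0 min |
| dusk | 0.10 M |  | 5.0 min |
| noon | 0.030 M |  | 5.0 min |

- east (time / min: single ring / %, substrate / %): 0.667: 8.8, 73.5; 1.33: 18.3, 55.8; 2.00: 21.4, 44.5; 2.50: 25.6, 35.9
- south-west (time / min: single ring / %, substrate / %): 0.667: 8.9, 55.3; 1.33: 14.1, 38.4; 2.00: 15.8, 27.4; 2.50: 18.6, 21.5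
- south (time / min: single ring / %, substrate / %): 0.200: 1.3, 62.2; 0.500: 5.3, 40.3; 1.00: 7.9, 22.4; 2.50: 10.9, 8.5

(standard deviation of a reading: 1 percentage point)

- the flasks by amount of single ring, in percent of the substrate charged, highest first, at 5.0 min (summer / midnight / dawn / autumn / dusk / noon)
- the amount of single ring, in percent of the substrate charged of the flask you put first, at 5.0 min
- the amount of single ring, in percent of the substrate charged of the flask you put last, at 5.0 min



From the charge to its last reading the east run loses substrate at 0.410 /min around a logarithmic mean of 0.0106 M, while the south run up to its first reading loses it at 2.37 /min around 0.127 M, a much faster loss. So I write −dS/dt = aS + bS·S, with S the substrate, and these two points give a = 0.231 /min and b = 16.8 /M/min.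

The quantity to carry is the crossover concentration c = a/b = 0.0137 M, the substrate level at which the two paths take substrate equally. Single ring at the last reading drops from 25.6% in the east run to 10.9% in the south run, so I give it to the first-order path, whose selectivity at any moment is c/(c+S). Integrating with charge C and time t gives S/(c+S) = [C/(c+C)]exp(−at), and single ring as a fraction of the charge is P = f(c/C)ln[(c+C)/(c+S)]. Here f, the part of that path read as single ring, averages 71.0% over the last readings of the east, south-west and south runs.

At 5.0 min, twice the last reading, I commit to 36.3% for midnight and 13.9% for summer, far less, with the others ranked between them by rising charge.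

The forecast reads midnight > autumn > noon > dawn > dusk > summer, with 35.5% and 13.5%, holding that “only about three-quarters of the first-order flux reaches single ring”. The flask gives midnight > autumn > noon > dawn > dusk > summer, with 36.3% and 13.3%.

    2 substrate → open dimer (k = 0.140 /M/s)
    substrate + open dimer → open trimer (k = 0.0210 /M/s)
    open dimer → ring dimer (k = 0.00520 /s)
    substrate ⇌ single ring (K = 5.80, k = 0.00290 /s)
    substrate ⇌ dormant form (K = 0.550, k = 0.00100 /s)

In summer the forward rate of 2 substrate into open dimer starts at 14.5 times the forward rate of substrate into single ring and stands at 0.66 of it at 5.00 min. Summer's substrate is then 0.00686 M, below c. For the neighbour of summer charged at 0.26 M, 19.0 times c, the same reckoning gives 9.87%, and the computed flask holds 9.21% of single ring.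

The earlier runs and the new flask come from a simulation on assumed constants; the scatter is artificial.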